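The runs were computed on assumed constants; the scatter is artificial.

In a one-step world every bit of starting material lost would reappear as target, but the oak run lost 11.4% by 120 s and shows 7.4% of target beside 3.8% of side product. You therefore have two lines to follow, and the new flasks differ from oak in their charges and run for longer.

| flask | starting material | coupling partner | transfer agent | initiator | remark | time |
|---|---|---|---|---|---|---|
| oak | 0.18 M | 2 equiv | 0.027 M | 10 mol% | run made earlier |  |
| zeta | 0.18 M | 2.00 equiv | 0.0180 M | 10 mol% |  | 6.0 min |
| beta | 0.18 M | 2.60 equiv | 0.0180 M | 10 mol% |  | 6.0 min |
| delta | 0.18 M | 3.40 equiv | 0.0180 M | 10 mol% |  | 6.0 min |

oak run (percent of the starting material charged)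

| time / s | starting material / % | target / % | first chain carrier / % | side product / % |
|---|---|---|---|---|
| 12.0 | 98.7 | 0.6 | 0 | 0.3 |
| 30.0 | 96.7 | 1.9 | 0.5 | 1.0 |
| 60.0 | 94.0 | 3.4 | 0 | 2.1 |
| 90.0 | 91.4 | 6.1 | 0 | 2.8 |
| 120 | 88.6 | 7.4 | 0 | 3.8 |

(standard deviation of a reading: 0.3 percentage points)

- steps thought possible: starting material + second chain carrier -> by-product + first chain carrier; 2 second chain carrier -> ended chains; coupling partner + first chain carrier -> target + second chain carrier; initiator -> 2 initiating radical; 2 idle radical -> ended radicals; transfer agent + first chain carrier -> side product + idle radical; starting material + initiating radical -> capped initiator + first chain carrier
- no earlier run changes the charge of transfer agent; that part of a forecast is a guess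

* which of these there is most of at the end, counted by the starting material in it, zeta (target / side product / first chain carrier / starting material)
* which of these there is most of at the end, counted by the starting material in it, beta (target / side product / first chain carrier / starting material)
* which of these there is most of at the end, counted by the starting material in it, delta (target / side product / first chain carrier / starting material)
* amount of the one of these that there is most of at the end, in percent of the starting material charged, zeta
* amount of the one of these that there is most of at the end, in percent of the starting material charged, beta
* amount of the one of these that there is most of at the end, in percent of the starting material charged, delta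

Here is my own reckoning, as a ladder of time scales. On the fastest rung, the first chain carrier reads at most 0.5% against a scatter of 0.3 percentage points, so I treat the carriers as a steady state from the first reading at 12.0 s. What remains are slow lines, and the next rung is the oak window of 120 s, where I replace each curve by its mean slope. The mean rate of target per unit of c(coupling partner) is g = 0.103 /M/min, a fraction of the starting material charged, and g times c(coupling partner) is a pseudo-first-order rate.

The mean hides a curve: target gained 3.4% in the first 60.0 s and 4 points in the next 1.00 min. That step is close to the scatter, but it warns that the line may run low.

The next rung is the transfer agent. Oak's side-product rate is 0.00342 M/min, read at 0.027 M of transfer agent, and held for the 6.0 min asked it adds up to 0.0205 M, more than the 0.0180 M charged here. That rate belongs to a larger charge and should fall as the agent goes, so I take the charge as a ceiling on side product, 10.0% of the starting material, and not as a forecast of it.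

Then g times c(coupling partner) times time gives target of 22.2% in zeta, 28.9% in beta and 37.7% in delta. With side product at its ceiling, that leaves 67.8%, 61.1% and 52.3% of starting material, so I expect starting material on top in each.

The forecast differs: it names target, target and target, at 47%, 61% and 76%, expecting that “the chains lengthen late in the run”.

The flasks end with starting material, starting material and starting material on top, at 61.6%, 59.2% and 56.9%.

    starting material + second chain carrier → by-product + first chain carrier (k = 5000 /M/s)
    2 second chain carrier → ended chains (k = 2.00 × 10⁸ /M/s)
    coupling partner + first chain carrier → target + second chain carrier (k = 4100 /M/s)
    initiator → 2 initiating radical (k = 0.00210 /s)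
    2 idle radical → ended radicals (k = 2.40 × 10⁸ /M/s)
    transfer agent + first chain carrier → side product + idle radical (kL = 34000 /M/s)
    starting material + initiating radical → capped initiator + first chain carrier (k = 61000 /M/s)

On beta, g gave 28.9% of target against the 33.9% found, on the low side that the oak slopes warned of. A neighbouring flask is beta at 0.31 M of starting material, with the same equivalents of coupling partner, the same 0.0180 M of transfer agent and the same time, which raises c(coupling partner) to 0.806 M. There g gives 49.7% of target, and the ceiling on side product, now 5.81% of the larger charge, leaves 44.5% of starting material, which puts target on top. That flask ends with target on top, at 49.7% against 45.5% of starting material.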